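The route rests on cutting the single bond between the vinylic CH of the (E)-trisubstituted alkene nearer the cyclohexane ring and the chain CH2 next to it, the sp2–sp3 link of the 1,5-diene. Both carbons enter as electrophiles: a nickel-catalysed electroreductive decarboxylative alkenylation joins an (E)-alkenyl iodide bearing the (S)-2,2-dimethyl-6-methylidenecyclohexyl ring to the primary radical released from an N-acyloxyphthalimide that already carries the second (E)-alkene and the furan-2(5H)-one ring. One operation forges the bond, keeps both alkene geometries and gives the target without protecting groups. The acid precursor is one carbon longer than the chain it delivers; that carbon leaves as CO2.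

Key step: step 13

Assumption: the (R,R)-enantiomer of the ANDEN-phenyl bisphosphine ligand is taken to deliver the (S)-ketone 4; should the sense of induction prove opposite, the (S,S)-ligand is used with no other change.

Remark: compounds 17, 18 and 19 are racemic at a carbinol centre that step 10 destroys.

**Fragment 1 (alkenyl iodide)**

Step 1
Reactants: 1 3-methylcyclohex-2-en-1-one
Product: 3 prop-2-en-1-yl 3,3-dimethylcyclohex-1-en-1-yl carbonate, via bromomagnesium enolate 2 (not isolated)
Conditions: MeMgBr, CuBr·SMe2 (5 mol%), THF, −20 °C; then allyl chloroformate, TMEDA, −78 °C to rt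
Reagents that add atoms: methylmagnesium bromide C[Mg]Br; allyl chloroformate C=CCOC(Cl)=O
Why: Copper-catalysed conjugate addition of the Grignard reagent builds the gem-dimethyl carbon and leaves a regiodefined magnesium enolate, which the hard chloroformate acylates on oxygen so that the enol double bond is fixed toward the quaternary carbon (1,4-addition with enolate trapping; no stereocentre is formed).

Step 2
Reactants: 3 prop-2-en-1-yl 3,3-dimethylcyclohex-1-en-1-yl carbonate
Product: 4 (2S)-3,3-dimethyl-2-(prop-2-en-1-yl)cyclohexan-1-one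
Conditions: Pd2(dba)3·CHCl3 (2.5 mol%), (R,R)-ANDEN-phenyl bisphosphine ligand (5.5 mol%), 1,4-dioxane, rt
Reagents that add atoms: none
Why: Decarboxylative palladium-catalysed asymmetric allylic alkylation (Tsuji–Trost type) ionises the carbonate to a ligand-bound allylpalladium cation and the enolate, which recombine at the carbon next to the gem-dimethyl group faster than the enolate can equilibrate, the chiral pocket of the ligand selecting the enolate face and so setting the (S)-configured tertiary centre.

Step 3
Reactants: 4 (2S)-3,3-dimethyl-2-(prop-2-en-1-yl)cyclohexan-1-one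
Product: 5 (2S)-1,1-dimethyl-3-methylidene-2-(prop-2-en-1-yl)cyclohexane
Conditions: Zn, CH2Br2, TiCl4, THF/CH2Cl2, 0 °C to rt
Reagents that add atoms: dibromomethane BrCBr
Why: Takai–Lombardo methylenation uses a non-basic zinc–titanium methylene reagent that converts hindered, enolisable ketones into exocyclic alkenes without epimerising the adjacent stereocentre.

Step 4
Reactants: 5 (2S)-1,1-dimethyl-3-methylidene-2-(prop-2-en-1-yl)cyclohexane
Product: 7 3-[(1S)-2,2-dimethyl-6-methylidenecyclohexyl]propan-1-ol, via trialkylborane 6 (not isolated)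
Conditions: Sia2BH (from BH3·THF and 2-methylbut-2-ene), THF, 0 °C; then NaOH, H2O2, 0 °C to rt
Reagents that add atoms: hydrogen peroxide OO
Why: Hydroboration–oxidation with the bulky dialkylborane adds boron to the terminal carbon of the monosubstituted alkene far faster than to the hindered 1,1-disubstituted exocyclic alkene, and oxidation with retention gives the primary alcohol.

Step 5
Reactants: 7 3-[(1S)-2,2-dimethyl-6-methylidenecyclohexyl]propan-1-ol
Product: 8 3-[(1S)-2,2-dimethyl-6-methylidenecyclohexyl]propanal
Conditions: TEMPO (10 mol%), PhI(OAc)2, CH2Cl2, rt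
Reagents that add atoms: none
Why: Oxoammonium-mediated (TEMPO-catalysed) oxidation stops cleanly at the aldehyde and does not touch the exocyclic alkene or the stereocentre.

Step 6
Reactants: 8 3-[(1S)-2,2-dimethyl-6-methylidenecyclohexyl]propanal
Product: 9 (2S)-2-(but-3-yn-1-yl)-1,1-dimethyl-3-methylidenecyclohexane
Conditions: dimethyl (1-diazo-2-oxopropyl)phosphonate, K2CO3, MeOH, 0 °C to rt
Reagents that add atoms: dimethyl (1-diazo-2-oxopropyl)phosphonate COP(=O)(OC)C(=[N+]=[N-])C(C)=O
Why: Seyferth–Gilbert homologation in its Ohira–Bestmann form adds the diazomethylphosphonate anion to the aldehyde, and loss of phosphate and N2 with 1,2-hydrogen shift gives the terminal alkyne under mild carbonate base.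

Step 7
Reactants: 9 (2S)-2-(but-3-yn-1-yl)-1,1-dimethyl-3-methylidenecyclohexane
Product: 11 (2S)-2-[(3E)-4-iodo-3-methylbut-3-en-1-yl]-1,1-dimethyl-3-methylidenecyclohexane, via alkenyldimethylalane 10 (not isolated)
Conditions: Me3Al, Cp2ZrCl2 (25 mol%), CH2Cl2, 0 °C to rt; then I2, THF, −30 °C to 0 °C
Reagents that add atoms: trimethylaluminium C[Al](C)C; iodine II
Why: Negishi zirconium-catalysed carboalumination adds methyl and aluminium syn across the terminal alkyne with methyl on the internal carbon, and iodinolysis of the alkenyl–aluminium bond with retention gives the (E)-iodide, the hindered 1,1-disubstituted exocyclic alkene being inert to this reagent.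

**Fragment 2 (redox-active ester)**

Step 8
Reactants: 12 3,3-diethoxyprop-1-ene; 13 4-bromofuran-2(5H)-one
Product: 16 3-(5-oxo-2,5-dihydrofuran-3-yl)propanal, via B-alkyl-9-BBN 14 (not isolated), via diethyl acetal 15 (not isolated)
Conditions: 12, 9-BBN, THF, 0 °C to rt; then 13, PdCl2(dppf) (5 mol%), K3PO4 (aq), THF/DMF, 50 °C; then 2 M HCl, rt
Reagents that add atoms: water O
Why: B-alkyl Suzuki–Miyaura coupling joins the primary alkylborane from anti-Markovnikov hydroboration to the alkenylpalladium bromide formed from the β-bromobutenolide, and the acidic work-up hydrolyses the acetal to the aldehyde.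

Step 9
Reactants: 16 3-(5-oxo-2,5-dihydrofuran-3-yl)propanal
Product: 17 4-(3-hydroxy-4-methylpent-4-en-1-yl)furan-2(5H)-one (racemic)
Conditions: 2-bromopropene, CrCl2 (4 equiv), NiCl2 (1 mol%), DMF, rt
Reagents that add atoms: 2-bromopropene CC(Br)=C
Why: The Nozaki–Hiyama–Kishi reaction generates an alkenylchromium nucleophile that adds only to the aldehyde and tolerates the butenolide, giving a racemic carbinol whose stereocentre is destroyed in the next step.

Step 10
Reactants: 17 4-(3-hydroxy-4-methylpent-4-en-1-yl)furan-2(5H)-one
Product: 20 ethyl (4E)-4-methyl-7-(5-oxo-2,5-dihydrofuran-3-yl)hept-4-enoate, via mixed orthoester 18 (not isolated), via ketene acetal 19 (not isolated)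
Conditions: MeC(OEt)3 (excess), EtCO2H (cat.), 140 °C, EtOH distilled off
Reagents that add atoms: triethyl orthoacetate CC(OCC)(OCC)OCC
Why: Johnson–Claisen rearrangement proceeds through a chair transition state with the carbinol substituent equatorial, so the [3,3] shift forms the new C–C bond and the (E)-trisubstituted alkene together.

Step 11
Reactants: 20 ethyl (4E)-4-methyl-7-(5-oxo-2,5-dihydrofuran-3-yl)hept-4-enoate
Product: 22 (4E)-4-methyl-7-(5-oxo-2,5-dihydrofuran-3-yl)hept-4-enoic acid, via dilithium hydroxy dicarboxylate 21 (not isolated)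
Conditions: LiOH (4 equiv), THF/H2O, rt; then 2 M HCl to pH 1–2, rt
Reagents that add atoms: lithium hydroxide [Li+].[OH-]
Why: Saponification cleaves the ethyl ester and opens the lactone to a (Z)-configured hydroxy enoate whose fixed geometry lets acidification close the butenolide again by lactonisation while the chain acid stays free.

Step 12
Reactants: 22 (4E)-4-methyl-7-(5-oxo-2,5-dihydrofuran-3-yl)hept-4-enoic acid
Product: 24 1,3-dioxoisoindolin-2-yl (4E)-4-methyl-7-(5-oxo-2,5-dihydrofuran-3-yl)hept-4-enoate, via O-acylisourea 23 (not isolated)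
Conditions: N-hydroxyphthalimide, DIC, DMAP (10 mol%), CH2Cl2, rt
Reagents that add atoms: N-hydroxyphthalimide ON1C(=O)c2ccccc2C1=O
Why: Carbodiimide-mediated (Steglich-type) esterification with N-hydroxyphthalimide turns the acid into the redox-active ester under neutral conditions that leave the butenolide intact.

**Fragment union**

Step 13
Reactants: 11 (2S)-2-[(3E)-4-iodo-3-methylbut-3-en-1-yl]-1,1-dimethyl-3-methylidenecyclohexane; 24 1,3-dioxoisoindolin-2-yl (4E)-4-methyl-7-(5-oxo-2,5-dihydrofuran-3-yl)hept-4-enoate
Product: 25 4-[(3E,7E)-10-[(1S)-2,2-dimethyl-6-methylidenecyclohexyl]-4,8-dimethyldeca-3,7-dien-1-yl]furan-2(5H)-one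
Conditions: 24 (1.5 equiv), NiCl2·6H2O (10 mol%), 2,2'-bipyridine (10 mol%), AgNO3 (0.3 equiv), LiCl, DMF, Mg anode, reticulated vitreous carbon cathode, constant current (about 2.5 F/mol), rt
Reagents that add atoms: none
Why: Nickel-catalysed electroreductive cross-electrophile coupling: cathodically generated low-valent nickel–bipyridine inserts into the C–I bond of 11 with retention of the (E)-geometry, single-electron reduction of 24 expels CO2 and phthalimide anion to leave the primary radical at the chain CH2, and capture of this radical by the alkenylnickel species followed by reductive elimination from trivalent nickel forges the C(sp2)–C(sp3) bond. The closest known reaction type is the nickel-catalysed decarboxylative alkenylation of N-acyloxyphthalimides with alkenyl halides or alkenylzinc reagents, which is established for polyene terpenoid chains. No ring is closed and no stereocentre is formed: the (S)-centre is remote and untouched, the alkenyl–nickel bond is configurationally stable, and the radical is only homoallylic to the second alkene, where its sole cyclisation is a reversible three-membered closure. Cross-selectivity over homocoupling rests on the different activation modes of the two electrophiles, two-electron oxidative addition for the iodide and one-electron reduction for the ester, helped by a modest excess of 24. The mild potential set by the nickel couple should leave the butenolide and the exocyclic alkene unreduced, and the β,β-disubstituted butenolide seven atoms away is a poor radical acceptor.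

**Compound list**

1 | 3-methylcyclohex-2-en-1-one | CC1=CC(=O)CCC1 | starting material
2 | bromomagnesium 3,3-dimethylcyclohex-1-en-1-olate (formed in the flask) | CC1(C)CCCC(O[Mg]Br)=C1 | intermediate
3 | prop-2-en-1-yl 3,3-dimethylcyclohex-1-en-1-yl carbonate | C=CCOC(=O)OC1=CC(C)(C)CCC1 | intermediate
4 | (2S)-3,3-dimethyl-2-(prop-2-en-1-yl)cyclohexan-1-one | O=C1CCCC(C)(C)[C@@H]1CC=C | intermediate
5 | (2S)-1,1-dimethyl-3-methylidene-2-(prop-2-en-1-yl)cyclohexane | C=C1CCCC(C)(C)[C@@H]1CC=C | intermediate
6 | {3-[(1S)-2,2-dimethyl-6-methylidenecyclohexyl]propyl}bis(3-methylbutan-2-yl)borane (formed in the flask) | C=C1CCCC(C)(C)[C@@H]1CCCB(C(C)C(C)C)C(C)C(C)C | intermediate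
7 | 3-[(1S)-2,2-dimethyl-6-methylidenecyclohexyl]propan-1-ol | C=C1CCCC(C)(C)[C@@H]1CCCO | intermediate
8 | 3-[(1S)-2,2-dimethyl-6-methylidenecyclohexyl]propanal | C=C1CCCC(C)(C)[C@@H]1CCC=O | intermediate
9 | (2S)-2-(but-3-yn-1-yl)-1,1-dimethyl-3-methylidenecyclohexane | C=C1CCCC(C)(C)[C@@H]1CCC#C | intermediate
10 | {(1E)-4-[(1S)-2,2-dimethyl-6-methylidenecyclohexyl]-2-methylbut-1-en-1-yl}dimethylalane (formed in the flask) | C=C1CCCC(C)(C)[C@@H]1CC/C(C)=C/[Al](C)C | intermediate
11 | (2S)-2-[(3E)-4-iodo-3-methylbut-3-en-1-yl]-1,1-dimethyl-3-methylidenecyclohexane | C=C1CCCC(C)(C)[C@@H]1CC/C(C)=C/I | intermediate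
12 | 3,3-diethoxyprop-1-ene | C=CC(OCC)OCC | starting material
13 | 4-bromofuran-2(5H)-one | BrC1=CC(=O)OC1 | starting material
14 | 9-(3,3-diethoxypropyl)-9-borabicyclo[3.3.1]nonane (formed in the flask) | CCOC(CCB1C2CCCC1CCC2)OCC | intermediate
15 | 4-(3,3-diethoxypropyl)furan-2(5H)-one (formed in the flask) | CCOC(CCC1=CC(=O)OC1)OCC | intermediate
16 | 3-(5-oxo-2,5-dihydrofuran-3-yl)propanal | O=CCCC1=CC(=O)OC1 | intermediate
17 | 4-(3-hydroxy-4-methylpent-4-en-1-yl)furan-2(5H)-one (racemic) | C=C(C)C(O)CCC1=CC(=O)OC1 | intermediate
18 | 4-[3-(1,1-diethoxyethoxy)-4-methylpent-4-en-1-yl]furan-2(5H)-one (racemic, formed in the flask) | CCOC(C)(OCC)OC(CCC1=CC(=O)OC1)C(C)=C | intermediate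
19 | 4-{3-[(1-ethoxyethenyl)oxy]-4-methylpent-4-en-1-yl}furan-2(5H)-one (racemic, formed in the flask) | C=C(OCC)OC(CCC1=CC(=O)OC1)C(C)=C | intermediate
20 | ethyl (4E)-4-methyl-7-(5-oxo-2,5-dihydrofuran-3-yl)hept-4-enoate | CCOC(=O)CC/C(C)=C/CCC1=CC(=O)OC1 | intermediate
21 | dilithium (2Z,6E)-3-(hydroxymethyl)-7-methyldeca-2,6-dienedioate (formed in the flask) | [Li+].[Li+].[O-]C(=O)CC/C(C)=C/CC/C(CO)=C/C([O-])=O | intermediate
22 | (4E)-4-methyl-7-(5-oxo-2,5-dihydrofuran-3-yl)hept-4-enoic acid | OC(=O)CC/C(C)=C/CCC1=CC(=O)OC1 | intermediate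
23 | O-acylisourea of 22 with N,N'-diisopropylcarbodiimide (formed in the flask) | CC(C)N=C(NC(C)C)OC(=O)CC/C(C)=C/CCC1=CC(=O)OC1 | intermediate
24 | 1,3-dioxoisoindolin-2-yl (4E)-4-methyl-7-(5-oxo-2,5-dihydrofuran-3-yl)hept-4-enoate | O=C(CC/C(C)=C/CCC1=CC(=O)OC1)ON1C(=O)c2ccccc2C1=O | intermediate
25 | 4-[(3E,7E)-10-[(1S)-2,2-dimethyl-6-methylidenecyclohexyl]-4,8-dimethyldeca-3,7-dien-1-yl]furan-2(5H)-one | C=C1CCCC(C)(C)[C@@H]1CC/C(C)=C/CC/C(C)=C/CCC1=CC(=O)OC1 | target

**Summary**

Total step count: 13. Longest linear sequence: 8 steps (steps 1 to 7, then step 13); the second branch runs through steps 8 to 12.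

**Steps most likely to fail**

Step 13. The coupling may suffer from hydrodehalogenation of the alkenylnickel intermediate, from hydrogen abstraction or dimerisation of the primary radical before nickel captures it, or from erosion of the (E)-geometry of the neighbouring alkene through reversible cyclopropylcarbinyl closure. The fallback replaces the radical union by a two-electron alkenyl–alkyl Negishi coupling; it sets out from 24 and 11 and comes back to the route at 25. Photochemical decarboxylative iodination of 24 (LiI, PPh3 cat., blue light, acetone) should give the primary iodide 4-[(3E)-6-iodo-4-methylhex-3-en-1-yl]furan-2(5H)-one F1. Zinc insertion (Zn dust, LiCl, THF, 40 °C) should then give [(3E)-3-methyl-6-(5-oxo-2,5-dihydrofuran-3-yl)hex-3-en-1-yl]zinc iodide F2. Coupling of this reagent with 11 under Pd(PPh3)4 in THF at rt should form the same bond with retention of the alkene geometry and give 25.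

Step 2. The allylation may lose enantioselectivity through poor facial discrimination at the hindered enolate carbon, or through proton transfer between product and enolate, which would also cause double allylation. The fallback sets the centre by enzymatic resolution; it sets out from 1 and comes back at 4.
- Conjugate addition to 1 as in step 1, with the enolate trapped by allyl bromide (DMPU), should give racemic 3,3-dimethyl-2-(prop-2-en-1-yl)cyclohexan-1-one F3.
- Reduction with LiBH(s-Bu)3 (THF, −78 °C) should give the racemic cis-alcohol, rac-(1R,2S)-3,3-dimethyl-2-(prop-2-en-1-yl)cyclohexan-1-ol F4, by equatorial hydride delivery.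
- Acylation with lipase from Burkholderia cepacia and vinyl acetate (t-BuOMe, 30 °C) is expected, by the usual empirical rule for secondary alcohols, to acylate the (1R)-enantiomer. This should give (1R,2S)-3,3-dimethyl-2-(prop-2-en-1-yl)cyclohexyl acetate F5, which is separated from the unreacted enantiomeric alcohol.
- Methanolysis (K2CO3, MeOH) should give (1R,2S)-3,3-dimethyl-2-(prop-2-en-1-yl)cyclohexan-1-ol F6, and buffered Dess–Martin oxidation should return 4 without epimerisation.

Step 8. The bromobutenolide may be consumed by base-mediated addition–elimination before oxidative addition, and slow transmetallation of the alkylborane may allow β-hydride elimination. The fallback replaces the palladium coupling by a copper-mediated conjugate addition–elimination; it sets out from 13 and comes back at 16. The Grignard reagent of 2-(2-bromoethyl)-1,3-dioxolane (Mg, THF) with CuBr·SMe2 at −78 °C should add to 13 and expel bromide to give 4-[2-(1,3-dioxolan-2-yl)ethyl]furan-2(5H)-one F7. Hydrolysis (2 M HCl, THF, rt) should then give 16.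

Further compounds
F1 | step 13 | 4-[(3E)-6-iodo-4-methylhex-3-en-1-yl]furan-2(5H)-one | ICC/C(C)=C/CCC1=CC(=O)OC1
F2 | step 13 | [(3E)-3-methyl-6-(5-oxo-2,5-dihydrofuran-3-yl)hex-3-en-1-yl]zinc iodide | I[Zn]CC/C(C)=C/CCC1=CC(=O)OC1
F3 | step 2 | racemic 3,3-dimethyl-2-(prop-2-en-1-yl)cyclohexan-1-one | O=C1CCCC(C)(C)C1CC=C
F4 | step 2 | rac-(1R,2S)-3,3-dimethyl-2-(prop-2-en-1-yl)cyclohexan-1-ol (both enantiomers of the cis-alcohol) | O[C@@H]1CCCC(C)(C)[C@@H]1CC=C.O[C@H]1CCCC(C)(C)[C@H]1CC=C
F5 | step 2 | (1R,2S)-3,3-dimethyl-2-(prop-2-en-1-yl)cyclohexyl acetate | CC(=O)O[C@@H]1CCCC(C)(C)[C@@H]1CC=C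
F6 | step 2 | (1R,2S)-3,3-dimethyl-2-(prop-2-en-1-yl)cyclohexan-1-ol | O[C@@H]1CCCC(C)(C)[C@@H]1CC=C
F7 | step 8 | 4-[2-(1,3-dioxolan-2-yl)ethyl]furan-2(5H)-one | O=C1OCC(CCC2OCCO2)=C1
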